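**Plan**

- Retrosynthetic cuts: last, the three aryl MOM ethers and the C4 ketone (carried as a silylated carbinol); then ring B at C5'–C6', C2'–C3', C4'–C5' and C1'–C2', giving an α'-diazo enone whose diazo carbon bears the geranyl group, plus methoxyacetylene; then the enone C=C (C1'–C6' of the target), giving a chroman-2-carbaldehyde and a geranylated β-ketophosphonate; finally the chroman back to a chromone-2-carboxylate made from 2,4,6-trihydroxyacetophenone and diethyl oxalate.
- Enabling feature: ring B is a resorcinol monomethyl ether with four different substituents at C1' (chroman C2), C2' (OH), C4' (OMe) and C5' (geranyl) and H at C3' and C6'. This is the pattern that a vinylketene/alkoxyalkyne benzannulation lays down in one regiodefined event.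
- Forward order: ring A comes with the starting material, ring C closes in step 1, the side chain is attached by olefination, ring B closes in step 11, then C4 is returned to the ketone and the MOM groups are removed.
- Stereochemistry: C2 (S) comes from asymmetric hydrogenation of the chromone-2-carboxylic acid and is carried through. C4 is a temporary substrate-controlled centre erased by oxidation. The E-alkene of the geranyl chain is bought with geranyl bromide.

Key step: step 11

Assumption: in step 3 the ligand antipode that leads to the 2S acid is used, to be fixed by one pilot hydrogenation because the sense of induction for this substrate cannot be read from a model; the 4S (2,4-cis) configuration written for 9 to 26 is the one expected from axial hydride delivery and is removed again in step 14.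

**Route**

Step 1
Reactants: 1 2,4,6-trihydroxyacetophenone; 2 diethyl oxalate
Product: 4 ethyl 5,7-dihydroxy-4-oxo-4H-chromene-2-carboxylate, via diketo ester 3 (not isolated)
Conditions: NaOEt, EtOH, reflux; then HCl, EtOH, reflux
Reagents that add atoms: none
Why: Claisen condensation of the methyl ketone with diethyl oxalate followed by acid-promoted cyclodehydration is the classical chromone-2-carboxylate synthesis; ring C closes by attack of an ortho phenol oxygen on the α-keto ester carbonyl and loss of water.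

Step 2
Reactants: 4 ethyl 5,7-dihydroxy-4-oxo-4H-chromene-2-carboxylate
Product: 6 5,7-bis(methoxymethoxy)-4-oxo-4H-chromene-2-carboxylic acid, via bis-MOM ethyl ester 5 (not isolated)
Conditions: NaH, MOMCl, DMF, 0 °C to rt; then LiOH, THF/H2O, 0 °C; 1 M HCl to pH 3, 0 °C
Reagents that add atoms: chloromethyl methyl ether (MOMCl), COCCl; lithium hydroxide, [Li+].[OH-]
Why: Williamson-type O-alkylation of both phenoxides (NaH is needed for the hydrogen-bonded C5 hydroxyl) followed by ester saponification should give the free acid; the MOM ethers tolerate every basic, hydride and organometallic step that follows.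

Step 3
Reactants: 6 5,7-bis(methoxymethoxy)-4-oxo-4H-chromene-2-carboxylic acid
Product: 7 (2S)-5,7-bis(methoxymethoxy)-4-oxochromane-2-carboxylic acid
Conditions: H2 (30 bar), Rh(cod)2BF4 (1 mol %), chiral ferrocenyl bisphosphine (Josiphos class, antipode as assumed above), Et3N (0.5 equiv), THF/MeOH, 25 °C
Reagents that add atoms: none
Why: Carboxylate-directed asymmetric hydrogenation of an α-aryloxy-α,β-unsaturated acid (chromone-2-carboxylic acids belong to this class) with a cationic monovalent rhodium–bisphosphine catalyst; two-point binding of carboxylate and C2=C3 to rhodium lets the ligand choose the alkene face and sets C2 as S, while the vinylogous aryl ketone and the arene should stay untouched.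

Step 4
Reactants: 7 (2S)-5,7-bis(methoxymethoxy)-4-oxochromane-2-carboxylic acid
Product: 9 methyl (2S,4S)-4-hydroxy-5,7-bis(methoxymethoxy)chromane-2-carboxylate, via keto methyl ester 8 (not isolated)
Conditions: Me3SiCHN2, PhMe/MeOH, 0 °C; then NaBH4, −10 °C
Reagents that add atoms: trimethylsilyldiazomethane, C[Si](C)(C)C=[N+]=[N-]
Why: Neutral diazoalkane esterification followed by borohydride reduction; hydride should add axially to the half-chair chromanone with the C2 ester equatorial, giving the 2,4-cis (4S) alcohol under substrate control, and not isolating 8 avoids racemisation of C2 by retro-oxa-Michael ring opening.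

Step 5
Reactants: 9 methyl (2S,4S)-4-hydroxy-5,7-bis(methoxymethoxy)chromane-2-carboxylate
Product: 10 methyl (2S,4S)-4-[(tert-butyldimethylsilyl)oxy]-5,7-bis(methoxymethoxy)chromane-2-carboxylate
Conditions: TBSCl, imidazole, DMAP (cat.), DMF, 35 °C
Reagents that add atoms: tert-butyldimethylsilyl chloride (TBSCl), CC(C)(C)[Si](C)(C)Cl
Why: Standard imidazole-mediated silylation of a secondary alcohol under non-acidic conditions, which keeps the electron-rich benzylic C4–O bond from ionising and masks C4 at the alcohol level so that C2 cannot be lost through a β-aryloxy ketone.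

Step 6
Reactants: 10 methyl (2S,4S)-4-[(tert-butyldimethylsilyl)oxy]-5,7-bis(methoxymethoxy)chromane-2-carboxylate
Product: 11 (2S,4S)-4-[(tert-butyldimethylsilyl)oxy]-5,7-bis(methoxymethoxy)chromane-2-carbaldehyde
Conditions: i-Bu2AlH, CH2Cl2, −78 °C; MeOH, then aq. KNaC4H4O6
Reagents that add atoms: none
Why: Partial reduction of an α-alkoxy ester at −78 °C through a chelated aluminium hemiacetal that collapses only on work-up is a reliable route to chroman-2-carbaldehydes; the aldehyde is used crude at once.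

Step 7
Reactants: 12 dimethyl (2-oxopropyl)phosphonate; 13 geranyl bromide
Product: 14 dimethyl [(5E)-6,10-dimethyl-2-oxoundeca-5,9-dien-1-yl]phosphonate
Conditions: NaH, THF, 0 °C; n-BuLi, 0 °C; 13, 0 °C to rt; H2O
Reagents that add atoms: none
Why: The 1,3-dianion of a β-ketophosphonate alkylates at its more reactive terminal carbon, and SN2 displacement on the primary allylic bromide keeps the E geometry of the geranyl unit.

Step 8
Reactants: 11 (2S,4S)-4-[(tert-butyldimethylsilyl)oxy]-5,7-bis(methoxymethoxy)chromane-2-carbaldehyde; 14 dimethyl [(5E)-6,10-dimethyl-2-oxoundeca-5,9-dien-1-yl]phosphonate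
Product: 15 (2S,4S)-4-[(tert-butyldimethylsilyl)oxy]-2-[(1E,6E)-7,11-dimethyl-3-oxododeca-1,6,10-trien-1-yl]-5,7-bis(methoxymethoxy)chromane
Conditions: LiCl, i-Pr2NEt, MeCN, 0 °C to rt
Reagents that add atoms: none
Why: Horner–Wadsworth–Emmons olefination under Masamune–Roush conditions uses only a weak amine base with lithium chelation, which suits an epimerisable α-oxygenated aldehyde, and the stabilised phosphonate anion should give the E-enone.

Step 9
Reactants: 15 (2S,4S)-4-[(tert-butyldimethylsilyl)oxy]-2-[(1E,6E)-7,11-dimethyl-3-oxododeca-1,6,10-trien-1-yl]-5,7-bis(methoxymethoxy)chromane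
Product: 17 (2S,4S)-4-[(tert-butyldimethylsilyl)oxy]-2-[(1E,6E)-4-diazo-7,11-dimethyl-3-oxododeca-1,6,10-trien-1-yl]-5,7-bis(methoxymethoxy)chromane, via trifluoroacetyl ketone 16 (not isolated)
Conditions: LiN(SiMe3)2, THF, −78 °C; CF3CO2CH2CF3; aq. NH4Cl; then MsN3, Et3N, H2O (1 equiv), MeCN, rt
Reagents that add atoms: methanesulfonyl azide (MsN3), CS(=O)(=O)N=[N+]=[N-]; 2,2,2-trifluoroethyl trifluoroacetate, O=C(OCC(F)(F)F)C(F)(F)F (its CF3CO group is found in 16 only)
Why: Detrifluoroacetylative diazo transfer: the kinetic α'-lithium enolate of the enone is C-acylated by the trifluoroacetate, and the activated 1,3-diketone takes the diazo group from the sulfonyl azide and loses the trifluoroacetyl group as the N-sulfonyl amide (Regitz-type transfer), the standard way to α'-diazo enones.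

Step 10
Reactants: 18 chloroacetaldehyde dimethyl acetal
Product: 19 methoxyacetylene
Conditions: NaNH2, liq. NH3, −33 °C; then cold satd aq. NaCl; distilled into cold ClCH2CH2Cl
Reagents that add atoms: none
Why: Twofold base-induced elimination (HCl, then methanol) with excess amide gives sodium methoxyacetylide, which is protonated on aqueous work-up; this is the standard preparation of the volatile 1-alkoxyalkynes.

Step 11
Reactants: 17 (2S,4S)-4-[(tert-butyldimethylsilyl)oxy]-2-[(1E,6E)-4-diazo-7,11-dimethyl-3-oxododeca-1,6,10-trien-1-yl]-5,7-bis(methoxymethoxy)chromane; 19 methoxyacetylene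
Product: 24 (2S,4S)-4-[(tert-butyldimethylsilyl)oxy]-2-{5-[(2E)-3,7-dimethylocta-2,6-dien-1-yl]-2-hydroxy-4-methoxyphenyl}-5,7-bis(methoxymethoxy)chromane, via vinylketene 20 (not isolated), via vinylcyclobutenone 21 (not isolated), via dienylketene 22 (not isolated), via cyclohexadienone 23 (not isolated)
Conditions: 19 (5 equiv), hν (300 nm, Pyrex), degassed ClCH2CH2Cl, 5 °C; then 80 °C (sealed tube)
Reagents that add atoms: none
Why: Direct irradiation expels N2 from 17 and the alkenyl carbon migrates from the carbonyl carbon to the diazo carbon (Wolff rearrangement, forming C5'–C6') to give vinylketene 20 with the geranyl group on its α-carbon; 19 then adds across the ketene C=C in a [2+2] cycloaddition (C2'–C3' and C4'–C5'), the four-membered ring of 21 opens by conrotatory 4π-electrocyclic cleavage to dienylketene 22, and 6π-electrocyclisation (C1'–C2') gives dienone 23, which enolises to the phenol. The closest known reaction type is the Danheiser benzannulation in its photochemical variant, in which α'-diazo enones and alkoxy- or siloxyalkynes give resorcinol derivatives. Ring B is closed by the pericyclic, disrotatory 6π step and aromatised by tautomerisation, whereas the cyclobutenone ring is only a relay and does not survive. No stereocentre is created in 24, because the sp3 centres of 21 and 23 vanish on aromatisation, and C2 and C4 of the chroman lie outside the reacting π-system under neutral, base-free conditions. Two selectivities are needed: the regiochemistry of the [2+2], secured by the polarisation of the ynol ether (its nucleophilic unsubstituted carbon bonds to the electrophilic ketene carbonyl carbon, which puts OMe meta to the new OH and next to the geranyl-bearing carbon), and Wolff shift in preference to 1,2-hydrogen shift from the geranyl CH2, which is favoured by direct unsensitised excitation, by the good migratory aptitude of the sp2 carbon and by an excess of the ketene trap. Heating after irradiation should drive remaining 21 through to the phenol, since ring opening is reversible and only the isomer of 22 with the vinyl group cis to the ketenyl carbon can cyclise.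

Step 12
Reactants: 24 (2S,4S)-4-[(tert-butyldimethylsilyl)oxy]-2-{5-[(2E)-3,7-dimethylocta-2,6-dien-1-yl]-2-hydroxy-4-methoxyphenyl}-5,7-bis(methoxymethoxy)chromane
Product: 25 (2S,4S)-4-[(tert-butyldimethylsilyl)oxy]-2-{5-[(2E)-3,7-dimethylocta-2,6-dien-1-yl]-4-methoxy-2-(methoxymethoxy)phenyl}-5,7-bis(methoxymethoxy)chromane
Conditions: MOMCl, i-Pr2NEt, CH2Cl2, 0 °C to rt
Reagents that add atoms: chloromethyl methyl ether (MOMCl), COCCl
Why: O-alkylation of the new phenol masks the electron-rich resorcinol ring before the oxidation in step 14 and adds no extra deprotection step, since it leaves together with the other two MOM groups.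

Step 13
Reactants: 25 (2S,4S)-4-[(tert-butyldimethylsilyl)oxy]-2-{5-[(2E)-3,7-dimethylocta-2,6-dien-1-yl]-4-methoxy-2-(methoxymethoxy)phenyl}-5,7-bis(methoxymethoxy)chromane
Product: 26 (2S,4S)-2-{5-[(2E)-3,7-dimethylocta-2,6-dien-1-yl]-4-methoxy-2-(methoxymethoxy)phenyl}-5,7-bis(methoxymethoxy)chroman-4-ol
Conditions: Bu4NF, THF, 0 °C to rt
Reagents that add atoms: none
Why: Fluoride cleaves the Si–O bond under non-acidic conditions, which the acid-labile flavan-4-ol and the MOM ethers tolerate.

Step 14
Reactants: 26 (2S,4S)-2-{5-[(2E)-3,7-dimethylocta-2,6-dien-1-yl]-4-methoxy-2-(methoxymethoxy)phenyl}-5,7-bis(methoxymethoxy)chroman-4-ol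
Product: 27 (2S)-2-{5-[(2E)-3,7-dimethylocta-2,6-dien-1-yl]-4-methoxy-2-(methoxymethoxy)phenyl}-5,7-bis(methoxymethoxy)chroman-4-one
Conditions: Dess–Martin periodinane, NaHCO3, CH2Cl2, 0 °C to rt
Reagents that add atoms: none
Why: Dess–Martin oxidation of the benzylic secondary alcohol under buffered, base-free conditions removes the temporary C4 centre without giving the flavanone a chance to open to the chalcone, so C2 stays S.

Step 15
Reactants: 27 (2S)-2-{5-[(2E)-3,7-dimethylocta-2,6-dien-1-yl]-4-methoxy-2-(methoxymethoxy)phenyl}-5,7-bis(methoxymethoxy)chroman-4-one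
Product: 28 Kuwanon U, (2S)-2-{5-[(2E)-3,7-dimethylocta-2,6-dien-1-yl]-2-hydroxy-4-methoxyphenyl}-5,7-dihydroxychroman-4-one
Conditions: 3 M aq. HCl/MeOH (1:10), 40 °C
Reagents that add atoms: none
Why: Acid-catalysed acetal exchange removes the three aryl MOM ethers as dimethoxymethane; the aryl methyl ether, the trisubstituted alkenes (no ortho hydroxyl next to the geranyl group) and the C2 centre should survive, because flavanone ring opening is base-promoted.

**Compound list**

1 | 2,4,6-trihydroxyacetophenone | CC(=O)c1c(O)cc(O)cc1O | starting material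
2 | diethyl oxalate | CCOC(=O)C(=O)OCC | starting material
3 | ethyl 2,4-dioxo-4-(2,4,6-trihydroxyphenyl)butanoate (Claisen adduct, not isolated) | CCOC(=O)C(=O)CC(=O)c1c(O)cc(O)cc1O | intermediate
4 | ethyl 5,7-dihydroxy-4-oxo-4H-chromene-2-carboxylate | CCOC(=O)c1cc(=O)c2c(O)cc(O)cc2o1 | intermediate
5 | ethyl 5,7-bis(methoxymethoxy)-4-oxo-4H-chromene-2-carboxylate (not isolated) | CCOC(=O)c1cc(=O)c2c(OCOC)cc(OCOC)cc2o1 | intermediate
6 | 5,7-bis(methoxymethoxy)-4-oxo-4H-chromene-2-carboxylic acid | OC(=O)c1cc(=O)c2c(OCOC)cc(OCOC)cc2o1 | intermediate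
7 | (2S)-5,7-bis(methoxymethoxy)-4-oxochromane-2-carboxylic acid | OC(=O)[C@@H]1CC(=O)c2c(OCOC)cc(OCOC)cc2O1 | intermediate
8 | methyl (2S)-5,7-bis(methoxymethoxy)-4-oxochromane-2-carboxylate (not isolated) | COC(=O)[C@@H]1CC(=O)c2c(OCOC)cc(OCOC)cc2O1 | intermediate
9 | methyl (2S,4S)-4-hydroxy-5,7-bis(methoxymethoxy)chromane-2-carboxylate | COC(=O)[C@@H]1C[C@H](O)c2c(OCOC)cc(OCOC)cc2O1 | intermediate
10 | methyl (2S,4S)-4-[(tert-butyldimethylsilyl)oxy]-5,7-bis(methoxymethoxy)chromane-2-carboxylate | COC(=O)[C@@H]1C[C@H](O[Si](C)(C)C(C)(C)C)c2c(OCOC)cc(OCOC)cc2O1 | intermediate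
11 | (2S,4S)-4-[(tert-butyldimethylsilyl)oxy]-5,7-bis(methoxymethoxy)chromane-2-carbaldehyde | O=C[C@@H]1C[C@H](O[Si](C)(C)C(C)(C)C)c2c(OCOC)cc(OCOC)cc2O1 | intermediate
12 | dimethyl (2-oxopropyl)phosphonate | COP(=O)(CC(C)=O)OC | starting material
13 | geranyl bromide, (2E)-1-bromo-3,7-dimethylocta-2,6-diene | BrC/C=C(\C)CCC=C(C)C | starting material
14 | dimethyl [(5E)-6,10-dimethyl-2-oxoundeca-5,9-dien-1-yl]phosphonate | COP(=O)(CC(=O)CC/C=C(\C)CCC=C(C)C)OC | intermediate
15 | (2S,4S)-4-[(tert-butyldimethylsilyl)oxy]-2-[(1E,6E)-7,11-dimethyl-3-oxododeca-1,6,10-trien-1-yl]-5,7-bis(methoxymethoxy)chromane | O=C(/C=C/[C@@H]1C[C@H](O[Si](C)(C)C(C)(C)C)c2c(OCOC)cc(OCOC)cc2O1)CC/C=C(\C)CCC=C(C)C | intermediate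
16 | (2S,4S)-4-[(tert-butyldimethylsilyl)oxy]-2-[(1E,6E)-7,11-dimethyl-3-oxo-4-(trifluoroacetyl)dodeca-1,6,10-trien-1-yl]-5,7-bis(methoxymethoxy)chromane (not isolated) | O=C(/C=C/[C@@H]1C[C@H](O[Si](C)(C)C(C)(C)C)c2c(OCOC)cc(OCOC)cc2O1)C(C(=O)C(F)(F)F)C/C=C(\C)CCC=C(C)C | intermediate
17 | (2S,4S)-4-[(tert-butyldimethylsilyl)oxy]-2-[(1E,6E)-4-diazo-7,11-dimethyl-3-oxododeca-1,6,10-trien-1-yl]-5,7-bis(methoxymethoxy)chromane | O=C(/C=C/[C@@H]1C[C@H](O[Si](C)(C)C(C)(C)C)c2c(OCOC)cc(OCOC)cc2O1)C(=[N+]=[N-])C/C=C(\C)CCC=C(C)C | intermediate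
18 | chloroacetaldehyde dimethyl acetal | COC(CCl)OC | starting material
19 | methoxyacetylene | COC#C | intermediate
20 | vinylketene: ketene carbon double-bonded to a carbon bearing the geranyl group and the (E)-2-(chroman-2-yl)vinyl group (not isolated) | O=C=C(C/C=C(\C)CCC=C(C)C)/C=C/[C@@H]1C[C@H](O[Si](C)(C)C(C)(C)C)c2c(OCOC)cc(OCOC)cc2O1 | intermediate
21 | 3-methoxy-4-geranyl-4-[(E)-2-(chroman-2-yl)vinyl]cyclobut-2-en-1-one, mixture at the quaternary carbon (not isolated) | O=C1C=C(OC)C1(C/C=C(\C)CCC=C(C)C)/C=C/[C@@H]2C[C@H](O[Si](C)(C)C(C)(C)C)c3c(OCOC)cc(OCOC)cc3O2 | intermediate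
22 | dienylketene O=C=CH–C(OMe)=C(geranyl)–CH=CH–(chroman-2-yl), vinyl cis to the ketenyl carbon (not isolated) | O=C=C/C(OC)=C(/C/C=C(\C)CCC=C(C)C)\C=C\[C@@H]1C[C@H](O[Si](C)(C)C(C)(C)C)c2c(OCOC)cc(OCOC)cc2O1 | intermediate
23 | 6-(chroman-2-yl)-4-geranyl-3-methoxycyclohexa-2,4-dien-1-one, keto tautomer of 24 (not isolated) | O=C1C=C(OC)C(C/C=C(\C)CCC=C(C)C)=CC1[C@@H]2C[C@H](O[Si](C)(C)C(C)(C)C)c3c(OCOC)cc(OCOC)cc3O2 | intermediate
24 | (2S,4S)-4-[(tert-butyldimethylsilyl)oxy]-2-{5-[(2E)-3,7-dimethylocta-2,6-dien-1-yl]-2-hydroxy-4-methoxyphenyl}-5,7-bis(methoxymethoxy)chromane | COc1cc(O)c([C@@H]2C[C@H](O[Si](C)(C)C(C)(C)C)c3c(OCOC)cc(OCOC)cc3O2)cc1C/C=C(\C)CCC=C(C)C | intermediate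
25 | (2S,4S)-4-[(tert-butyldimethylsilyl)oxy]-2-{5-[(2E)-3,7-dimethylocta-2,6-dien-1-yl]-4-methoxy-2-(methoxymethoxy)phenyl}-5,7-bis(methoxymethoxy)chromane | COc1cc(OCOC)c([C@@H]2C[C@H](O[Si](C)(C)C(C)(C)C)c3c(OCOC)cc(OCOC)cc3O2)cc1C/C=C(\C)CCC=C(C)C | intermediate
26 | (2S,4S)-2-{5-[(2E)-3,7-dimethylocta-2,6-dien-1-yl]-4-methoxy-2-(methoxymethoxy)phenyl}-5,7-bis(methoxymethoxy)chroman-4-ol | COc1cc(OCOC)c([C@@H]2C[C@H](O)c3c(OCOC)cc(OCOC)cc3O2)cc1C/C=C(\C)CCC=C(C)C | intermediate
27 | (2S)-2-{5-[(2E)-3,7-dimethylocta-2,6-dien-1-yl]-4-methoxy-2-(methoxymethoxy)phenyl}-5,7-bis(methoxymethoxy)chroman-4-one | COc1cc(OCOC)c([C@@H]2CC(=O)c3c(OCOC)cc(OCOC)cc3O2)cc1C/C=C(\C)CCC=C(C)C | intermediate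
28 | Kuwanon U, (2S)-2-{5-[(2E)-3,7-dimethylocta-2,6-dien-1-yl]-2-hydroxy-4-methoxyphenyl}-5,7-dihydroxychroman-4-one | COc1cc(O)c([C@@H]2CC(=O)c3c(O)cc(O)cc3O2)cc1C/C=C(\C)CCC=C(C)C | target

**Step count and risks**

Total: 15 steps. Longest linear sequence: 13 steps (steps 1–6, 8, 9, 11–15); steps 7 and 10 are side branches.

Step 11 (key step). The carbene or excited diazo ketone may undergo 1,2-hydrogen shift from the geranyl CH2 to a cross-conjugated dienone in place of the Wolff shift. The branched diazo ketone may also photolyse sluggishly because the two electron-rich arenes absorb part of the light. The fallback sets out from aldehyde 11 and phosphonate 12 and comes back to the route at 25; it also bypasses steps 8 and 9. Olefination of 11 with 12 under the conditions of step 8 would give the methyl enone F1. Kinetic enolisation with LiN(SiMe3)2, trifluoroacetylation to the trifluoroacetyl ketone F2 and diazo transfer from MsN3 would give the terminal diazo enone F3. Its carbene carbon has no neighbouring C–H on the non-carbonyl side, so only the Wolff shift is open. Irradiation with 19 would then run through the vinylketene F4, the methoxycyclobutenone F5, the dienylketene F6 and the cyclohexadienone F7 to the phenol F8, which lacks the geranyl group. Iodination of its phenoxide (I2, NaHCO3, THF/H2O), directed para to the hydroxyl and hence to C5' and sparing the non-phenolic ring A, would give the iodophenol F9. MOMCl/i-Pr2NEt would give the aryl iodide F10. Iodine–lithium exchange (t-BuLi, THF, −78 °C), transmetalation with CuBr·SMe2 and allylic substitution on geranyl bromide 13 would deliver 25.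

Step 3. Enantioface discrimination may be poor on this peri-substituted, electron-rich chromone acid, the ketone may be over-reduced, or the acidic substrate may slowly strip a MOM group in the alcoholic solvent. The fallback sets out from 6 and comes back at 7. Hydrogenation of 6 over an achiral catalyst (Rh(cod)2BF4/Ph2P(CH2)4PPh2, H2, THF/MeOH) would give the racemic keto acid F11. Crystallisation of its salt with 1-phenylethylamine (whichever antipode gives the less soluble salt of the 2S acid) would give the diastereomerically pure ammonium carboxylate F12, and cold dilute acid would free 7.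

Step 8. The α-aryloxy aldehyde 11 may epimerise at C2 under the amine base before it is olefinated, which would surface as the 2R enantiomer after step 14, or it may be lost by hydration and self-condensation on handling. The fallback sets out from ester 10 and comes back at 15. LiBH4 (THF, 0 °C) would reduce 10 to the primary alcohol F13. Dess–Martin oxidation of F13 in CH2Cl2 in the presence of the stabilised keto ylide F14 (made from Ph3P=CHC(O)CH3 by deprotonation with n-BuLi at −78 °C and alkylation with 13) would trap aldehyde 11 as it forms, under base-free Wittig conditions, and give 15.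

Further compounds
F1 | step 11 | (2S,4S)-4-[(tert-butyldimethylsilyl)oxy]-5,7-bis(methoxymethoxy)-2-[(1E)-3-oxobut-1-en-1-yl]chromane | CC(=O)/C=C/[C@@H]1C[C@H](O[Si](C)(C)C(C)(C)C)c2c(OCOC)cc(OCOC)cc2O1
F2 | step 11 | (2S,4S)-4-[(tert-butyldimethylsilyl)oxy]-5,7-bis(methoxymethoxy)-2-[(1E)-6,6,6-trifluoro-3,5-dioxohex-1-en-1-yl]chromane | O=C(CC(=O)C(F)(F)F)/C=C/[C@@H]1C[C@H](O[Si](C)(C)C(C)(C)C)c2c(OCOC)cc(OCOC)cc2O1
F3 | step 11 | (2S,4S)-4-[(tert-butyldimethylsilyl)oxy]-2-[(1E)-4-diazo-3-oxobut-1-en-1-yl]-5,7-bis(methoxymethoxy)chromane | [N-]=[N+]=CC(=O)/C=C/[C@@H]1C[C@H](O[Si](C)(C)C(C)(C)C)c2c(OCOC)cc(OCOC)cc2O1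
F4 | step 11 | vinylketene O=C=CH–CH=CH–(chroman-2-yl) | O=C=C/C=C/[C@@H]1C[C@H](O[Si](C)(C)C(C)(C)C)c2c(OCOC)cc(OCOC)cc2O1
F5 | step 11 | 3-methoxy-4-[(E)-2-(chroman-2-yl)vinyl]cyclobut-2-en-1-one | O=C1C=C(OC)C1/C=C/[C@@H]2C[C@H](O[Si](C)(C)C(C)(C)C)c3c(OCOC)cc(OCOC)cc3O2
F6 | step 11 | dienylketene O=C=CH–C(OMe)=CH–CH=CH–(chroman-2-yl) | O=C=C/C(OC)=C\C=C\[C@@H]1C[C@H](O[Si](C)(C)C(C)(C)C)c2c(OCOC)cc(OCOC)cc2O1
F7 | step 11 | 6-(chroman-2-yl)-3-methoxycyclohexa-2,4-dien-1-one | O=C1C=C(OC)C=CC1[C@@H]2C[C@H](O[Si](C)(C)C(C)(C)C)c3c(OCOC)cc(OCOC)cc3O2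
F8 | step 11 | (2S,4S)-4-[(tert-butyldimethylsilyl)oxy]-2-(2-hydroxy-4-methoxyphenyl)-5,7-bis(methoxymethoxy)chromane | COc1ccc([C@@H]2C[C@H](O[Si](C)(C)C(C)(C)C)c3c(OCOC)cc(OCOC)cc3O2)c(O)c1
F9 | step 11 | (2S,4S)-4-[(tert-butyldimethylsilyl)oxy]-2-(2-hydroxy-5-iodo-4-methoxyphenyl)-5,7-bis(methoxymethoxy)chromane | COc1cc(O)c([C@@H]2C[C@H](O[Si](C)(C)C(C)(C)C)c3c(OCOC)cc(OCOC)cc3O2)cc1I
F10 | step 11 | (2S,4S)-4-[(tert-butyldimethylsilyl)oxy]-2-[5-iodo-4-methoxy-2-(methoxymethoxy)phenyl]-5,7-bis(methoxymethoxy)chromane | COc1cc(OCOC)c([C@@H]2C[C@H](O[Si](C)(C)C(C)(C)C)c3c(OCOC)cc(OCOC)cc3O2)cc1I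
F11 | step 3 | racemic 5,7-bis(methoxymethoxy)-4-oxochromane-2-carboxylic acid | OC(=O)C1CC(=O)c2c(OCOC)cc(OCOC)cc2O1
F12 | step 3 | 1-phenylethylammonium (2S)-5,7-bis(methoxymethoxy)-4-oxochromane-2-carboxylate (single diastereomer; configuration of the amine not encoded in the SMILES) | CC([NH3+])c1ccccc1.[O-]C(=O)[C@@H]1CC(=O)c2c(OCOC)cc(OCOC)cc2O1
F13 | step 8 | [(2S,4S)-4-[(tert-butyldimethylsilyl)oxy]-5,7-bis(methoxymethoxy)chroman-2-yl]methanol | OC[C@@H]1C[C@H](O[Si](C)(C)C(C)(C)C)c2c(OCOC)cc(OCOC)cc2O1
F14 | step 8 | (5E)-6,10-dimethyl-1-(triphenylphosphoranylidene)undeca-5,9-dien-2-one | O=C(C=P(c1ccccc1)(c1ccccc1)c1ccccc1)CC/C=C(\C)CCC=C(C)C
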